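## Structural features

The target is a guaiane ester: a cyclopentane (ring A, C1–C5) fused through C1 and C5 to a seven-membered ring (C1, C5, C6, C7, C8, C9, C10). C4 carries the C15 methyl and a tertiary hydroxyl, C6 a free secondary hydroxyl, C7 the isopropyl group (C11–C13), O8 a 4-hydroxybenzoate, C9 is a CH2, and C10 carries the C14 methyl on the tetrasubstituted C1=C10 alkene. Five stereocentres stand in an unbroken row from C4 to C8, (4S,5S,6R,7S,8S): H5, H6 and H7 share one face, O4, O6 and the isopropyl group share the other, and O8 is trans to the isopropyl group. O4 and O6 are 1,3-syn across the ring-fusion carbon C5, so whatever groups they carry sit close together. The fragile parts are the tertiary C4 carbinol (elimination under acid), the aryl ester with a free hydroxyl 1,3 to it at C6 (acyl migration or cleavage under base), the phenol, and the C1=C10 alkene, which can leave its position. The real difficulty is to close the seven-membered ring with the alkene in one defined place while setting C5 and C6 next to a quaternary centre, and then to tell three oxygens apart, only one of which is acylated. The key step exploits the sequence C10=C1–C5(H)–C6(H)–C7 together with the C9 methylene that joins C8 to C10: with a C7=C8 alkene in place, this is a cyclohepta-1,4-diene whose cis hydrogens at C5 and C6 are the imprint of a boat Cope rearrangement of a cis-divinylcyclopropane built from C10, C9 and C8.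

## Logic of the disconnections

27 from 26. The O–Si bonds at O4, O6 and the phenol oxygen are cut last. All three masks are silyl groups, so they fall in one operation and 27 needs no selective reaction among four oxygens. The forward step must not create an alkoxide at O6 beside the O8 ester.

26 from 24 and 25. The O8–acyl bond is cut because it is the only link between the terpenoid and the aryl part. 25 is bought and 24 has a single free hydroxyl. The forward step is an acylation of a secondary alcohol flanked by the isopropyl-bearing carbon.

24 from 22. The C8–O and C7–H bonds are cut together, since both lie on one face and so come from a syn addition to the C7=C8 alkene. This trades two stereocentres and the O8 function for an alkene that the ring-forming step leaves in exactly this place. The forward step must put boron on C8, attack the face away from the O6 silyl ether, and leave C1=C10 alone.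

22 from 20, and 20 from 19. The C14–H bonds are exchanged for C14–O bonds. C14 has to be an ester during the carbenoid step, where it is the acceptor group, and only afterwards becomes the methyl group. The forward steps need a hydride substitution at C14 without allylic shift.

19 from 11 and 17, through 18. The C9–C10 and C5–C6 bonds are cut. The C10=C1–C5–C6–C7=C8 diene with C9 between C8 and C10 is the retron of a cis-divinylcyclopropane Cope rearrangement, and the cis hydrogens at C5 and C6 match its boat geometry. The bicycle falls into a cyclopentene with one bought stereocentre and an achiral diene; the forward step makes two bonds, one ring and two stereocentres. It demands catalyst control of the carbenoid face, cyclopropanation only at the terminal alkene of 17, the (1E) geometry of 17, and a boat that tolerates two silyl ethers close together.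

17 from 16, 16 from 13 and 14, 13 from 12. The O–Si bond and then the C7=C8 bond of 16 are cut (aldol retron). Because 12 and 14 are both enolisable, 12 is first turned into 13, which can only be the nucleophile. The forward silylation must give the (1E) enol ether.

11 from 10. The C10=N2 bond is cut. C10 is acidic enough for diazo transfer because it is both α to the ester and allylic. The forward product must be handled cold.

10 from 9, and 9 from 8. The C5–H bond is traced back to a C5–O bond. A direct dehydration of the C5 carbinol is not used: its hydroxyl is cis to H1, so there is no anti hydrogen, and the tertiary O4 would react first. As a ketone, C5 can enolise only toward C1, so the enol triflate fixes the C1=C5 alkene and is then reduced. The forward step must enolise the ketone and not the ester.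

8 from 7, and 7 from 6. The O4–Si bond is cut and C5 is returned to the alcohol level. Oxidation tells the two hydroxyls of 6 apart without a protecting group, and silylation after it avoids silyl migration between cis oxygens.

6 from 5, and 5 from 3 and 4. The C1–C10 bond is cut, with one ester carbon added back. The epoxide makes C1 electrophilic and 4 brings the two-carbon chain. The forward opening must go to C1 and not to C5.

3 from 2, and 2 from 1. The epoxide C–O bonds and then the C1=C5 ring alkene are cut. 1 already holds the C4 stereocentre with its methyl and oxygen and two alkenes placed for ring closure, so the only stereocentre not made in the route is bought.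

## Other disconnections considered

Alternative 1: The cut takes C5 out from between C1 and C6, which turns the seven-membered ring back into a benzene ring and opens ring A at C1–C5; the precursor is diazoketone A1. Forward, Rh2(S-PTTL)4 would make a carbenoid at C5 that adds to the C1–C6 arene bond and the adduct opens electrocyclically to dihydroazulenone A2 (intramolecular Buchner reaction).
- In its favour: the arene supplies six ring carbons already carrying the C10 methyl, the C7 isopropyl group and O8, and one step closes ring A and makes the seven-membered ring. The way to the bicycle is shorter than in the chosen plan, which is a point where this alternative is the better one.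
- Against it here: A2 has a single stereocentre, C5, which is α to the C4 ketone and allylic and so would be prone to enolise. C6 carries no oxygen. C7 and C8 would have to be set on a conjugated triene whose three alkenes must be told apart. The methyl addition at C4 would need facial control from that labile C5. The carbenoid must also choose between the two ortho bonds of the arene.
- Comparison: on structure, A2 brings C14, the isopropyl group and O8 in place (equal or better), but 19 already holds three of the five centres and both O4 and O6. On mechanism, both plans use a dirhodium carbenoid followed by a pericyclic event and are equally well founded for the ring construction. On step economy, the gain before the key step would be lost in a longer and less controlled sequence after it.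

Alternative 2: The cut opens ring A at C1–C5, C2–C3 and C3–C4, which also opens the seven-membered ring, and leaves the open-chain allenyne A3 and carbon monoxide. Forward, [Rh(CO)2Cl]2 under CO would couple the alkyne, the terminal allene double bond and CO to dienone A4 (allenic Pauson–Khand reaction).
- In its favour: three C–C bonds and both rings form in one step, one bond more than in the chosen key step (better). The C6–C7–C8 triad would be set beforehand by acyclic methods. The C1=C10 alkene arrives with its C14 methyl, so no ester-to-methyl adjustment is needed (better).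
- Against it here: A4 has a C3 ketone that the target lacks and a C4=C5 enone alkene where the target needs the tertiary carbinol and the C5 hydrogen. The follow-up would be reduction at C5 with facial control, oxygenation at C4, methyl already present, and removal of the C3 oxygen, all beside a C6 silyl ether that is γ to the enone and open to vinylogous elimination. A3 with three stereocentres, an alkyne and a 1,1-disubstituted allene would itself take many steps.
- Comparison: on structure, ring A comes over-oxidised at C3 and under-functionalised at C4, whereas the chosen plan brings C4 in at the right level from 1. On mechanism, a rhodium-mediated ring closure carries the strategy in both plans and the two are equal in standing. On step economy, this alternative would be longer overall.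

Alternative 3: The cut is the C8–C9 bond, re-formed as C8–C1, which contracts the seven-membered ring to ring B of the cis-fused diquinane A5 with an isopropenyl group (C9, C10, C14) on C1. Forward, irradiation near 300 nm would cleave C8–C1 and recombine the acyl carbon with C9 (1,3-acyl shift) to give cycloheptenone A6.
- In its favour: A6 maps onto the target more closely than 19. It has the C14 methyl, the C1=C10 alkene, the four centres C4–C7 and a C8 carbonyl, so only reduction, acylation and desilylation would remain (better after the key step). The rigid cis-fused diquinane gives predictable faces for setting those centres (equal or better).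
- Against it here: A5, with a quaternary C1 beside the ketone and four stereocentres, would be a long synthesis in itself. A6 is again a β,γ-unsaturated ketone absorbing at the same wavelength, so the shift would be reversible and lead toward a photostationary mixture. Decarbonylation and cleavage on the C7 side, which would scramble C7, compete. The C8 reduction would need hydride on the face of the isopropyl group and O6, the more hindered one.
- Comparison: on structure, A6 is ahead of 19. On mechanism, a radical-pair photoreaction is harder to steer than the concerted cyclopropanation and Cope steps. On step economy, the gain after the key step would be outweighed by the route to A5.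

Key step: step 13

Assumptions:
- (S)-Linalool of high enantiomeric purity and 4-(tert-butyldimethylsilyloxy)benzoic acid are taken as purchasable.
- Names of bicyclic compounds use guaiane carbon numbers (C11 isopropyl methine, C14 the carbon on C10, C15 the methyl on C4), with every stereocentre given by its CIP descriptor.
- Rh2(R-DOSP)4 is taken to show the sense of induction it shows with monosubstituted alkenes and aryl- or vinyldiazoacetates, which corresponds to the (1S,2R) cyclopropane 18.

## Route

Step 1
Reactants: 1 (S)-linalool
Product: 2 (1S)-1-methylcyclopent-2-en-1-ol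
Conditions: second-generation Grubbs catalyst (H2IMes)(PCy3)Cl2Ru=CHPh (0.5 mol %), CH2Cl2, 40 °C
Reagents that add atoms: none
Why: Ring-closing metathesis between the vinyl group and the trisubstituted alkene closes the five-membered ring and expels volatile 2-methylpropene, which drives the reaction; the carbinol carbon is untouched, so C4 of the target is fixed here as S.

Step 2
Reactants: 2 (1S)-1-methylcyclopent-2-en-1-ol
Product: 3 (1R,2S,5R)-2-methyl-6-oxabicyclo[3.1.0]hexan-2-ol
Conditions: VO(acac)2 (2 mol %), t-BuOOH, CH2Cl2, 0 °C to rt
Reagents that add atoms: tert-butyl hydroperoxide, CC(C)(C)OO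
Why: Hydroxyl-directed epoxidation of an allylic alcohol: the vanadate ester of the tertiary alcohol delivers oxygen to the face it sits on and should give the cis-epoxy alcohol as one diastereomer; both new centres are erased later and serve only to give one defined compound.

Step 3
Reactants: 3 (1R,2S,5R)-2-methyl-6-oxabicyclo[3.1.0]hexan-2-ol; 4 dimethyl malonate
Product: 5 dimethyl 2-[(1R,2R,3S)-2,3-dihydroxy-3-methylcyclopentyl]propanedioate
Conditions: 4 (2 equiv), NaOMe (1.5 equiv), MeOH, reflux; aq NH4Cl
Reagents that add atoms: none
Why: SN2 opening of an epoxide by a malonate anion: attack should go to the epoxide carbon remote from the fully substituted carbinol (less hindered, not inductively deactivated) and anti to the C–O bond, which forms the C1–C10 bond and leaves a cis-diol with the malonate trans to the secondary hydroxyl.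

Step 4
Reactants: 5 dimethyl 2-[(1R,2R,3S)-2,3-dihydroxy-3-methylcyclopentyl]propanedioate
Product: 6 methyl 2-[(1R,2R,3S)-2,3-dihydroxy-3-methylcyclopentyl]acetate
Conditions: LiCl, H2O, DMSO, 150 °C
Reagents that add atoms: none
Why: Krapcho dealkoxycarbonylation: chloride demethylates one ester and the carboxylate loses CO2, leaving the acetic ester; the trans placing of the side chain and the secondary hydroxyl disfavours closure to a strained trans-fused lactone.

Step 5
Reactants: 6 methyl 2-[(1R,2R,3S)-2,3-dihydroxy-3-methylcyclopentyl]acetate
Product: 7 methyl 2-[(1R,3S)-3-hydroxy-3-methyl-2-oxocyclopentyl]acetate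
Conditions: IBX, DMSO, rt
Reagents that add atoms: none
Why: Oxidation of a secondary alcohol by a hypervalent iodine reagent: IBX turns 1,2-diols into α-hydroxy ketones without C–C cleavage and cannot touch the tertiary alcohol, so the two hydroxyls are told apart without a protecting group.

Step 6
Reactants: 7 methyl 2-[(1R,3S)-3-hydroxy-3-methyl-2-oxocyclopentyl]acetate
Product: 8 methyl 2-[(1R,3S)-3-methyl-2-oxo-3-(triethylsilyloxy)cyclopentyl]acetate
Conditions: Et3SiOTf, 2,6-lutidine, CH2Cl2, −78 to 0 °C
Reagents that add atoms: triethylsilyl trifluoromethanesulfonate, CC[Si](CC)(CC)OS(=O)(=O)C(F)(F)F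
Why: Silylation of a hindered tertiary alcohol with a silyl triflate and a hindered pyridine; it is done after the neighbouring oxygen has become a ketone, so no 1,2-silyl migration between cis oxygens can occur, and before enolate chemistry, so no α-ketol rearrangement can start from a free alkoxide.

Step 7
Reactants: 8 methyl 2-[(1R,3S)-3-methyl-2-oxo-3-(triethylsilyloxy)cyclopentyl]acetate
Product: 9 methyl 2-[(3S)-3-methyl-3-(triethylsilyloxy)-2-(trifluoromethanesulfonyloxy)cyclopent-1-en-1-yl]acetate
Conditions: KN(SiMe3)2, THF, −78 °C; PhNTf2, −78 to 0 °C
Reagents that add atoms: N-phenylbis(trifluoromethanesulfonimide), O=S(=O)(N(c1ccccc1)S(=O)(=O)C(F)(F)F)C(F)(F)F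
Why: Enol triflate formation by O-sulfonylation of a ketone enolate: the ketone can enolise only toward C1 because C4 is quaternary, and its α-hydrogen is far more acidic than those of the ester, so the C1=C5 alkene is placed without ambiguity and the C1 centre is removed.

Step 8
Reactants: 9 methyl 2-[(3S)-3-methyl-3-(triethylsilyloxy)-2-(trifluoromethanesulfonyloxy)cyclopent-1-en-1-yl]acetate
Product: 10 methyl 2-[(3S)-3-methyl-3-(triethylsilyloxy)cyclopent-1-en-1-yl]acetate
Conditions: Pd(OAc)2 (5 mol %), PPh3 (10 mol %), HCO2H, Et3N, DMF, 60 °C
Reagents that add atoms: none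
Why: Palladium-catalysed reduction of an enol triflate by formate (oxidative addition, formate exchange, loss of CO2, C–H reductive elimination) replaces the C5 oxygen by hydrogen with the alkene held at C1=C5; the mild amine buffer should not move the alkene into conjugation with the ester.

Step 9
Reactants: 10 methyl 2-[(3S)-3-methyl-3-(triethylsilyloxy)cyclopent-1-en-1-yl]acetate
Product: 11 methyl 2-diazo-2-[(3S)-3-methyl-3-(triethylsilyloxy)cyclopent-1-en-1-yl]acetate
Conditions: 4-acetamidobenzenesulfonyl azide, DBU, MeCN, 0 °C to rt
Reagents that add atoms: 4-acetamidobenzenesulfonyl azide, CC(=O)Nc1ccc(cc1)S(=O)(=O)N=[N+]=[N-]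
Why: Regitz diazo transfer: DBU forms the extended enolate of the β,γ-unsaturated ester, which attacks the sulfonyl azide at the α-carbon to give the vinyldiazoacetate; the product is kept cold and used promptly because vinyldiazo compounds slowly close to pyrazoles.

Step 10
Reactants: 12 3-methylbutanal (isovaleraldehyde)
Product: 13 (E)-N-cyclohexyl-3-methylbutan-1-imine
Conditions: cyclohexylamine, K2CO3, Et2O, 0 °C to rt
Reagents that add atoms: cyclohexylamine, NC1CCCCC1
Why: Condensation of an aldehyde with a primary amine gives the imine, which turns the aldehyde into a component that can act only as the nucleophile of a directed aldol.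

Step 11
Reactants: 13 (E)-N-cyclohexyl-3-methylbutan-1-imine; 14 acetaldehyde
Product: 16 (2E)-2-(propan-2-yl)but-2-enal, via β-hydroxy imine 15 (not isolated)
Conditions: LiN(i-Pr)2, THF, 0 °C; 14, −78 °C; aq oxalic acid, reflux
Reagents that add atoms: none
Why: Directed aldol condensation through a metalated imine: the lithiated imine can only be the nucleophile and acetaldehyde only the electrophile, so the statistical mixture of a crossed aldol between two enolisable aldehydes is avoided; acid hydrolysis frees the aldehyde and dehydrates the aldol to the more stable E-enal.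

Step 12
Reactants: 16 (2E)-2-(propan-2-yl)but-2-enal
Product: 17 tert-butyl(dimethyl){[(1E)-2-(propan-2-yl)buta-1,3-dien-1-yl]oxy}silane
Conditions: t-BuMe2SiOTf, Et3N, Et2O, 0 °C to rt
Reagents that add atoms: tert-butyldimethylsilyl trifluoromethanesulfonate, CC(C)(C)[Si](C)(C)OS(=O)(=O)C(F)(F)F
Why: Soft enolisation of an enal: O-silylation of the carbonyl and loss of a γ-proton give the 1-siloxydiene; the enal should react from its favoured s-trans conformation, which puts the silyloxy group trans to the vinyl group (1E), the geometry the Cope step needs.

Step 13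
Reactants: 11 methyl 2-diazo-2-[(3S)-3-methyl-3-(triethylsilyloxy)cyclopent-1-en-1-yl]acetate; 17 tert-butyl(dimethyl){[(1E)-2-(propan-2-yl)buta-1,3-dien-1-yl]oxy}silane
Product: 19 methyl (4S,5S,6S)-6-(tert-butyldimethylsilyloxy)-4-(triethylsilyloxy)guaia-1(10),7-dien-14-oate, via cis-divinylcyclopropane 18 (not isolated)
Conditions: Rh2(R-DOSP)4 (1 mol %), 17 (3 equiv), hexanes, −40 °C to rt, slow addition of 11; then 50 °C
Reagents that add atoms: none
Why: This is a tandem cyclopropanation and Cope rearrangement, the known formal (4+3) annulation of rhodium vinylcarbenoids with 1-oxygenated dienes: the dirhodium prolinate expels N2 from 11 and the donor/acceptor carbenoid at C10 adds in a concerted, asynchronous way to the monosubstituted C8=C9 alkene of 17, the trisubstituted silyl enol ether being too hindered to compete. The three-membered ring (C10, C9, C8) closes by this (2+1) addition with the cyclopentenyl group cis to the dienyl residue, as is general for donor/acceptor carbenoids, and the catalyst should set C10 and C8 as (1S,2R). The cis-divinylcyclopropane 18 then closes the seven-membered ring by a [3,3] sigmatropic shift through a boat, in which C10–C8 breaks and C5–C6 forms suprafacially on both allyl units. C5 and C6 are controlled by this stereospecific transfer: H5 and H6 take the inside positions of the boat because the ring carbon C4 and the (1E)-silyloxy group are the outside substituents, so the hydrogens come out cis, and their absolute sense follows C10 and C8. The selectivity the step needs is the face of the carbenoid; the resident C4 centre is three bonds from the carbenoid carbon and should not override the catalyst, and because C4 is enantiopure any leakage would appear as a separable diastereomer. The new bond at C5 forms syn to the C4 silyloxy group, which brings the two silyl ethers into a 1,3-relationship in the boat, so gentle heating is planned to complete the rearrangement.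

Step 14
Reactants: 19 methyl (4S,5S,6S)-6-(tert-butyldimethylsilyloxy)-4-(triethylsilyloxy)guaia-1(10),7-dien-14-oate
Product: 20 (4S,5S,6S)-6-(tert-butyldimethylsilyloxy)-4-(triethylsilyloxy)guaia-1(10),7-dien-14-ol
Conditions: i-Bu2AlH, CH2Cl2, −78 to −20 °C; aq potassium sodium tartrate
Reagents that add atoms: none
Why: Reduction of a conjugated ester by an aluminium hydride gives the allylic alcohol by 1,2-addition; the silyl ethers and both alkenes are inert.

Step 15
Reactants: 20 (4S,5S,6S)-6-(tert-butyldimethylsilyloxy)-4-(triethylsilyloxy)guaia-1(10),7-dien-14-ol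
Product: 22 (4S,5S,6S)-6-(tert-butyldimethylsilyloxy)-4-(triethylsilyloxy)guaia-1(10),7-diene, via allylic mesylate 21 (not isolated)
Conditions: MsCl, Et3N, THF, −30 °C; LiBHEt3, −30 to 0 °C
Reagents that add atoms: none
Why: Sulfonylation of the primary allylic alcohol and SN2 displacement by a borohydride turn CH2OH into the C14 methyl group; substitution at the primary carbon should win over SN2′ delivery to the fully substituted C1, so the alkene stays at C1=C10.

Step 16
Reactants: 22 (4S,5S,6S)-6-(tert-butyldimethylsilyloxy)-4-(triethylsilyloxy)guaia-1(10),7-diene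
Product: 24 (4S,5S,6R,7R,8S)-6-(tert-butyldimethylsilyloxy)-4-(triethylsilyloxy)guai-1(10)-en-8-ol, via alkylborane 23 (not isolated)
Conditions: BH3·THF (1.1 equiv), THF, 0 °C; NaOH, H2O2, 0 °C to rt
Reagents that add atoms: hydrogen peroxide, OO
Why: Hydroboration–oxidation: boron adds to the less substituted C8 and hydrogen to C7 in a syn fashion on the face opposite the C6 silyloxy group, which allylic 1,2-strain with the isopropyl group turns pseudoaxial over the alkene, so C7 (isopropyl cis to O6) and C8 (oxygen trans to the isopropyl group) are set together. Oxidation goes with retention, and the more hindered tetrasubstituted C1=C10 alkene should react more slowly with a limited amount of borane.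

Step 17
Reactants: 24 (4S,5S,6R,7R,8S)-6-(tert-butyldimethylsilyloxy)-4-(triethylsilyloxy)guai-1(10)-en-8-ol; 25 4-(tert-butyldimethylsilyloxy)benzoic acid
Product: 26 (4S,5S,6R,7R,8S)-6-(tert-butyldimethylsilyloxy)-4-(triethylsilyloxy)guai-1(10)-en-8-yl 4-(tert-butyldimethylsilyloxy)benzoate
Conditions: 25, DCC, DMAP, CH2Cl2, rt
Reagents that add atoms: none
Why: Steglich esterification: the carbodiimide activates the acid and DMAP transfers the aroyl group to O8, the only free hydroxyl, with retention at C8; the phenol is already a silyl ether and cannot compete.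

Step 18
Reactants: 26 (4S,5S,6R,7R,8S)-6-(tert-butyldimethylsilyloxy)-4-(triethylsilyloxy)guai-1(10)-en-8-yl 4-(tert-butyldimethylsilyloxy)benzoate
Product: 27 (4S,5S,6R,7S,8S)-4,6-dihydroxyguai-1(10)-en-8-yl 4-hydroxybenzoate (CNP0392039.1)
Conditions: HF·pyridine, pyridine, THF, 0 °C to rt
Reagents that add atoms: none
Why: Fluoride cleavage of silyl ethers removes the aryl, tertiary and secondary silyl groups in one operation; the buffered acidic medium avoids the alkoxide that would let the aroyl group move from O8 to O6 or be cleaved.

## Compound list

1 | (S)-linalool, (3S)-3,7-dimethylocta-1,6-dien-3-ol | C=C[C@@](C)(O)CCC=C(C)C | starting material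
2 | (1S)-1-methylcyclopent-2-en-1-ol | C[C@@]1(O)C=CCC1 | intermediate
3 | (1R,2S,5R)-2-methyl-6-oxabicyclo[3.1.0]hexan-2-ol (epoxide cis to hydroxyl) | C[C@@]1(O)[C@@H]2O[C@@H]2CC1 | intermediate
4 | dimethyl malonate | COC(=O)CC(=O)OC | starting material
5 | dimethyl 2-[(1R,2R,3S)-2,3-dihydroxy-3-methylcyclopentyl]propanedioate | C[C@@]1(O)[C@H](O)[C@@H](C(C(=O)OC)C(=O)OC)CC1 | intermediate
6 | methyl 2-[(1R,2R,3S)-2,3-dihydroxy-3-methylcyclopentyl]acetate | C[C@@]1(O)[C@H](O)[C@@H](CC(=O)OC)CC1 | intermediate
7 | methyl 2-[(1R,3S)-3-hydroxy-3-methyl-2-oxocyclopentyl]acetate | C[C@@]1(O)C(=O)[C@@H](CC(=O)OC)CC1 | intermediate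
8 | methyl 2-[(1R,3S)-3-methyl-2-oxo-3-(triethylsilyloxy)cyclopentyl]acetate | C[C@@]1(O[Si](CC)(CC)CC)C(=O)[C@@H](CC(=O)OC)CC1 | intermediate
9 | methyl 2-[(3S)-3-methyl-3-(triethylsilyloxy)-2-(trifluoromethanesulfonyloxy)cyclopent-1-en-1-yl]acetate | C[C@@]1(O[Si](CC)(CC)CC)C(OS(=O)(=O)C(F)(F)F)=C(CC(=O)OC)CC1 | intermediate
10 | methyl 2-[(3S)-3-methyl-3-(triethylsilyloxy)cyclopent-1-en-1-yl]acetate | C[C@@]1(O[Si](CC)(CC)CC)C=C(CC(=O)OC)CC1 | intermediate
11 | methyl 2-diazo-2-[(3S)-3-methyl-3-(triethylsilyloxy)cyclopent-1-en-1-yl]acetate | COC(=O)C(=[N+]=[N-])C1=C[C@@](C)(O[Si](CC)(CC)CC)CC1 | intermediate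
12 | 3-methylbutanal (isovaleraldehyde) | CC(C)CC=O | starting material
13 | (E)-N-cyclohexyl-3-methylbutan-1-imine | CC(C)C/C=N/C1CCCCC1 | intermediate
14 | acetaldehyde | CC=O | starting material
15 | 3-[(cyclohexylimino)methyl]-4-methylpentan-2-ol (mixture of diastereomers, not isolated) | CC(O)C(C(C)C)C=NC1CCCCC1 | intermediate
16 | (2E)-2-(propan-2-yl)but-2-enal | C/C=C(/C=O)C(C)C | intermediate
17 | tert-butyl(dimethyl){[(1E)-2-(propan-2-yl)buta-1,3-dien-1-yl]oxy}silane | C=C/C(=C/O[Si](C)(C)C(C)(C)C)C(C)C | intermediate
18 | methyl (1S,2R)-2-[(1E)-1-(tert-butyldimethylsilyloxy)-3-methylbut-1-en-2-yl]-1-[(3S)-3-methyl-3-(triethylsilyloxy)cyclopent-1-en-1-yl]cyclopropane-1-carboxylate (not isolated) | COC(=O)[C@@]1(C2=C[C@@](C)(O[Si](CC)(CC)CC)CC2)C[C@@H]1/C(C(C)C)=C/O[Si](C)(C)C(C)(C)C | intermediate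
19 | methyl (4S,5S,6S)-6-(tert-butyldimethylsilyloxy)-4-(triethylsilyloxy)guaia-1(10),7-dien-14-oate | COC(=O)C1=C2CC[C@](C)(O[Si](CC)(CC)CC)[C@@H]2[C@H](O[Si](C)(C)C(C)(C)C)C(C(C)C)=CC1 | intermediate
20 | (4S,5S,6S)-6-(tert-butyldimethylsilyloxy)-4-(triethylsilyloxy)guaia-1(10),7-dien-14-ol | OCC1=C2CC[C@](C)(O[Si](CC)(CC)CC)[C@@H]2[C@H](O[Si](C)(C)C(C)(C)C)C(C(C)C)=CC1 | intermediate
21 | (4S,5S,6S)-6-(tert-butyldimethylsilyloxy)-4-(triethylsilyloxy)guaia-1(10),7-dien-14-yl methanesulfonate (not isolated) | CS(=O)(=O)OCC1=C2CC[C@](C)(O[Si](CC)(CC)CC)[C@@H]2[C@H](O[Si](C)(C)C(C)(C)C)C(C(C)C)=CC1 | intermediate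
22 | (4S,5S,6S)-6-(tert-butyldimethylsilyloxy)-4-(triethylsilyloxy)guaia-1(10),7-diene | CC1=C2CC[C@](C)(O[Si](CC)(CC)CC)[C@@H]2[C@H](O[Si](C)(C)C(C)(C)C)C(C(C)C)=CC1 | intermediate
23 | [(4S,5S,6R,7S,8S)-6-(tert-butyldimethylsilyloxy)-4-(triethylsilyloxy)guai-1(10)-en-8-yl]borane (not isolated) | CC1=C2CC[C@](C)(O[Si](CC)(CC)CC)[C@@H]2[C@H](O[Si](C)(C)C(C)(C)C)[C@H](C(C)C)[C@@H](B)C1 | intermediate
24 | (4S,5S,6R,7R,8S)-6-(tert-butyldimethylsilyloxy)-4-(triethylsilyloxy)guai-1(10)-en-8-ol | CC1=C2CC[C@](C)(O[Si](CC)(CC)CC)[C@@H]2[C@H](O[Si](C)(C)C(C)(C)C)[C@H](C(C)C)[C@@H](O)C1 | intermediate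
25 | 4-(tert-butyldimethylsilyloxy)benzoic acid | CC(C)(C)[Si](C)(C)Oc1ccc(cc1)C(=O)O | starting material
26 | (4S,5S,6R,7R,8S)-6-(tert-butyldimethylsilyloxy)-4-(triethylsilyloxy)guai-1(10)-en-8-yl 4-(tert-butyldimethylsilyloxy)benzoate | CC1=C2CC[C@](C)(O[Si](CC)(CC)CC)[C@@H]2[C@H](O[Si](C)(C)C(C)(C)C)[C@H](C(C)C)[C@@H](OC(=O)c2ccc(O[Si](C)(C)C(C)(C)C)cc2)C1 | intermediate
27 | (4S,5S,6R,7S,8S)-4,6-dihydroxyguai-1(10)-en-8-yl 4-hydroxybenzoate | CC1=C2CC[C@](C)(O)[C@@H]2[C@H](O)[C@H](C(C)C)[C@@H](OC(=O)c2ccc(O)cc2)C1 | target

## Step count and least certain steps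

Total step count: 18. Longest linear sequence: 15 steps (steps 1–9 and 13–18, from 1).

Step 13 (key step). The most likely failures are two. The catalyst may not fully control the carbenoid face in the presence of the C4 centre. The Cope rearrangement may also be slow, because the boat brings the silyl ethers on O4 and O6 close together, so the cyclopropane may linger and decay on heating. If only the sense of induction is wrong, Rh2(S-DOSP)4 is the direct remedy. The fallback moves stereocontrol from the catalyst to a covalently bound auxiliary. It sets out from 10: saponification (LiOH, THF/H2O) should give 2-[(3S)-3-methyl-3-(triethylsilyloxy)cyclopent-1-en-1-yl]acetic acid F1. Esterification with (R)-pantolactone (DCC, DMAP) should give (3R)-4,4-dimethyl-2-oxooxolan-3-yl 2-[(3S)-3-methyl-3-(triethylsilyloxy)cyclopent-1-en-1-yl]acetate F2. Diazo transfer as in step 9 should give the corresponding diazo ester (3R)-4,4-dimethyl-2-oxooxolan-3-yl 2-diazo-2-[(3S)-3-methyl-3-(triethylsilyloxy)cyclopent-1-en-1-yl]acetate F3. Decomposition with achiral Rh2(O2CC7H15)4 in the presence of 17 should lead, by the same cyclopropanation and Cope sequence, to (3R)-4,4-dimethyl-2-oxooxolan-3-yl (4S,5S,6S)-6-(tert-butyldimethylsilyloxy)-4-(triethylsilyloxy)guaia-1(10),7-dien-14-oate F4. LiAlH4 reduction removes the auxiliary and the fallback comes back to the route at 20. α-Hydroxy ester auxiliaries are a known way to impose facial selectivity on vinylcarbenoid cyclopropanations; the antipodal pantolactone would be used if it is the one that reinforces the required sense.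

Step 16. The most likely failure is poor discrimination by borane between the C7=C8 and C1=C10 alkenes. The fallback changes the order so that C1=C10 is deactivated by conjugation while C7=C8 is hydroborated. It sets out from 19: BH3·THF then buffered peroxide should give methyl (4S,5S,6R,7R,8S)-6-(tert-butyldimethylsilyloxy)-8-hydroxy-4-(triethylsilyloxy)guai-1(10)-en-14-oate F5. i-Bu2AlH should give (4S,5S,6R,7R,8S)-6-(tert-butyldimethylsilyloxy)-4-(triethylsilyloxy)guai-1(10)-ene-8,14-diol F6. Selective sulfonylation of the primary allylic hydroxyl (MsCl, Et3N, −40 °C) should give (4S,5S,6R,7R,8S)-6-(tert-butyldimethylsilyloxy)-8-hydroxy-4-(triethylsilyloxy)guai-1(10)-en-14-yl methanesulfonate F7, which is reduced in the same flask with LiBHEt3. The fallback comes back to the route at 24.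

Step 18. The most likely failure is incomplete cleavage of the hindered C6 silyl ether, followed by aroyl migration or elimination at C4 once the conditions are forced. The fallback removes the hindered silyl groups before the ester exists. It sets out from 24: Bu4NF in warm THF should give (4S,5S,6R,7R,8S)-guai-1(10)-ene-4,6,8-triol F8. Acylation with 25 (DCC, DMAP, −20 °C) should go to the less hindered O8, since the tertiary O4 and the doubly flanked O6 react more slowly, and give (4S,5S,6R,7S,8S)-4,6-dihydroxyguai-1(10)-en-8-yl 4-(tert-butyldimethylsilyloxy)benzoate F9. A brief treatment with HF·pyridine then cleaves the labile aryl silyl ether and the fallback comes back to the route at 27.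

Step 3. The most likely failure is slow or unselective opening of the hindered epoxide by the malonate anion, with methanolysis of the epoxide competing. The fallback makes the C1–C10 bond by enolate alkylation instead. It sets out from 3: LiAlH4 should open the epoxide at the remote carbon to give (1S,2R)-1-methylcyclopentane-1,2-diol F10. IBX should give (2S)-2-hydroxy-2-methylcyclopentan-1-one F11. Et3SiOTf and 2,6-lutidine should give (2S)-2-methyl-2-(triethylsilyloxy)cyclopentan-1-one F12. Its only possible enolate (LiN(i-Pr)2, THF, −78 °C) is alkylated with methyl bromoacetate, and the fallback comes back to the route at 8, as a mixture of C1 epimers that both lead to 9.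

## Further compounds

F1 | step 13 | 2-[(3S)-3-methyl-3-(triethylsilyloxy)cyclopent-1-en-1-yl]acetic acid | C[C@@]1(O[Si](CC)(CC)CC)C=C(CC(=O)O)CC1
F2 | step 13 | (3R)-4,4-dimethyl-2-oxooxolan-3-yl 2-[(3S)-3-methyl-3-(triethylsilyloxy)cyclopent-1-en-1-yl]acetate | CC1(C)COC(=O)[C@@H]1OC(=O)CC1=C[C@@](C)(O[Si](CC)(CC)CC)CC1
F3 | step 13 | (3R)-4,4-dimethyl-2-oxooxolan-3-yl 2-diazo-2-[(3S)-3-methyl-3-(triethylsilyloxy)cyclopent-1-en-1-yl]acetate | CC1(C)COC(=O)[C@@H]1OC(=O)C(=[N+]=[N-])C1=C[C@@](C)(O[Si](CC)(CC)CC)CC1
F4 | step 13 | (3R)-4,4-dimethyl-2-oxooxolan-3-yl (4S,5S,6S)-6-(tert-butyldimethylsilyloxy)-4-(triethylsilyloxy)guaia-1(10),7-dien-14-oate | CC1(C)COC(=O)[C@@H]1OC(=O)C1=C2CC[C@](C)(O[Si](CC)(CC)CC)[C@@H]2[C@H](O[Si](C)(C)C(C)(C)C)C(C(C)C)=CC1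
F5 | step 16 | methyl (4S,5S,6R,7R,8S)-6-(tert-butyldimethylsilyloxy)-8-hydroxy-4-(triethylsilyloxy)guai-1(10)-en-14-oate | COC(=O)C1=C2CC[C@](C)(O[Si](CC)(CC)CC)[C@@H]2[C@H](O[Si](C)(C)C(C)(C)C)[C@H](C(C)C)[C@@H](O)C1
F6 | step 16 | (4S,5S,6R,7R,8S)-6-(tert-butyldimethylsilyloxy)-4-(triethylsilyloxy)guai-1(10)-ene-8,14-diol | OCC1=C2CC[C@](C)(O[Si](CC)(CC)CC)[C@@H]2[C@H](O[Si](C)(C)C(C)(C)C)[C@H](C(C)C)[C@@H](O)C1
F7 | step 16 | (4S,5S,6R,7R,8S)-6-(tert-butyldimethylsilyloxy)-8-hydroxy-4-(triethylsilyloxy)guai-1(10)-en-14-yl methanesulfonate | CS(=O)(=O)OCC1=C2CC[C@](C)(O[Si](CC)(CC)CC)[C@@H]2[C@H](O[Si](C)(C)C(C)(C)C)[C@H](C(C)C)[C@@H](O)C1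
F8 | step 18 | (4S,5S,6R,7R,8S)-guai-1(10)-ene-4,6,8-triol | CC1=C2CC[C@](C)(O)[C@@H]2[C@H](O)[C@H](C(C)C)[C@@H](O)C1
F9 | step 18 | (4S,5S,6R,7S,8S)-4,6-dihydroxyguai-1(10)-en-8-yl 4-(tert-butyldimethylsilyloxy)benzoate | CC1=C2CC[C@](C)(O)[C@@H]2[C@H](O)[C@H](C(C)C)[C@@H](OC(=O)c2ccc(O[Si](C)(C)C(C)(C)C)cc2)C1
F10 | step 3 | (1S,2R)-1-methylcyclopentane-1,2-diol | C[C@@]1(O)[C@H](O)CCC1
F11 | step 3 | (2S)-2-hydroxy-2-methylcyclopentan-1-one | C[C@@]1(O)C(=O)CCC1
F12 | step 3 | (2S)-2-methyl-2-(triethylsilyloxy)cyclopentan-1-one | C[C@@]1(O[Si](CC)(CC)CC)C(=O)CCC1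
A1 | alternative 1 | 1-diazo-4-[4-methoxy-2-methyl-5-(propan-2-yl)phenyl]butan-2-one | Cc1cc(OC)c(C(C)C)cc1CCC(=O)C=[N+]=[N-]
A2 | alternative 1 | (8aR)-6-methoxy-4-methyl-7-(propan-2-yl)-3,8a-dihydroazulen-1(2H)-one | CC1=C2CCC(=O)[C@@H]2C=C(C(C)C)C(OC)=C1
A3 | alternative 2 | 6-(tert-butyldimethylsilyloxy)-8-methyl-5-(propan-2-yl)-4-(triethylsilyloxy)deca-8,9-dien-2-yne, configured at its C4, C5 and C6 as the target at C6, C7 and C8 | CC#C[C@H](O[Si](CC)(CC)CC)[C@H](C(C)C)[C@@H](O[Si](C)(C)C(C)(C)C)CC(C)=C=C
A4 | alternative 2 | 8-(tert-butyldimethylsilyloxy)-6-(triethylsilyloxy)guaia-1(10),4-dien-3-one, configured at C6, C7 and C8 as the target | CC1=C2CC(=O)C(C)=C2[C@H](O[Si](CC)(CC)CC)[C@H](C(C)C)[C@@H](O[Si](C)(C)C(C)(C)C)C1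
A5 | alternative 3 | cis-fused 6-methyl-3-(propan-2-yl)-1-(prop-1-en-2-yl)-4,6-bis(triethylsilyloxy)bicyclo[3.3.0]octan-2-one, configured as the target at guaiane C4 to C7 | CC(=C)[C@@]12CC[C@](C)(O[Si](CC)(CC)CC)[C@@H]1[C@H](O[Si](CC)(CC)CC)[C@H](C(C)C)C2=O
A6 | alternative 3 | 4,6-bis(triethylsilyloxy)guai-1(10)-en-8-one, configured at C4 to C7 as the target | CC1=C2CC[C@](C)(O[Si](CC)(CC)CC)[C@@H]2[C@H](O[Si](CC)(CC)CC)[C@H](C(C)C)C(=O)C1
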